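**Retrosynthetic overview**

1. Target 26 ⇐ singlet-oxygen ene reaction on a 4-methylpent-3-enyl chain (last step); the (Z)-enol ester ⇐ Ru-catalysed anti-Markovnikov addition of 3-methylbut-2-enoic acid to a C6 ethynyl group.
2. C7 acetonyl ⇐ acetyl-radical addition to a 7-methylidene enone, with C7–H delivered last (trans to the alkyne); C2 CH2OH ⇐ Morita–Baylis–Hillman reaction with formaldehyde.
3. C5 quaternary centre ⇐ copper-mediated 1,6-addition of the side chain to a cyclohepta-2,4-dienone, anti to the C6 alkynyl group.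
4. Key step: the seven-membered ring (the only ring) ⇐ radical one-carbon ring expansion of a 4-(dichloromethyl)cyclohex-2-enone (3-exo attack forms C3–C4, fragmentation, loss of a chlorine atom).
5. That enone ⇐ enantioselective desymmetrising conjugate alkynylation of the dienone from p-cresol and chloroform. Ring order: arene → cyclohexadienone → cycloheptadienone.

Assumption: the triisopropylsilyl group on the alkyne counts as a protecting group, and ring positions are numbered throughout as in the final cycloheptenone (C1 ring ketone, C2 CH2OH-bearing carbon, C5 quaternary carbon, C6 alkyne/enol-ester carbon, C7 acetonyl carbon).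

**Route**

Step 1
Reactants: 1 4-methylphenol (p-cresol); 2 trichloromethane (chloroform)
Product: 3 4-(dichloromethyl)-4-methylcyclohexa-2,5-dien-1-one
Conditions: CHCl3, 20% aq. NaOH, β-cyclodextrin, 60 °C
Reagents that add atoms: none
Why: Abnormal Reimer–Tiemann reaction: dichlorocarbene attacks the methyl-bearing para carbon of the phenoxide (ortho positions shielded by the cyclodextrin), and the resulting dienone cannot rearomatise; no stereocentre is formed.

Step 2
Reactants: 3 4-(dichloromethyl)-4-methylcyclohexa-2,5-dien-1-one; 4 ethynyltri(propan-2-yl)silane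
Product: 7 (4S,5R)-4-(dichloromethyl)-4-methyl-5-{[tri(propan-2-yl)silyl]ethynyl}cyclohex-2-en-1-one, via alkynylalane 5 (not isolated), via aluminium dienolate 6 (not isolated)
Conditions: 4, Me3Al, Et3N (10 mol%), toluene, 60 °C; then 3, Ni(acac)2 (5 mol%), chiral bis(oxazoline) ligand (6 mol%, enantiomer giving 5R), Et2O–toluene, −20 °C; aq. potassium sodium tartrate
Reagents that add atoms: none
Why: Proposed new method: nickel-catalysed conjugate transfer of the alkynyl group from the dimethylalkynylalane to one of the two enantiotopic enone halves of 3, the chiral nickel complex choosing the enone face so that the alkyne-bearing carbon is R (attack anti to the bulky CHCl2 group; the configuration of the quaternary carbon is irrelevant because that carbon becomes sp2 in step 3); the closest known reaction type is the nickel–bis(oxazoline)-catalysed enantioselective conjugate alkynylation of cyclohex-2-enone with alkynylalanes.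

Step 3
Reactants: 7 (4S,5R)-4-(dichloromethyl)-4-methyl-5-{[tri(propan-2-yl)silyl]ethynyl}cyclohex-2-en-1-one
Product: 8 (6S)-5-methyl-6-{[tri(propan-2-yl)silyl]ethynyl}cyclohepta-2,4-dien-1-one
Conditions: Bu3SnH (1.15 equiv, syringe pump), AIBN (10 mol%), NaHCO3, PhH, 80 °C
Reagents that add atoms: none
Why: Proposed new method: radical-chain one-carbon ring expansion of Dowd–Beckwith type, in which Bu3Sn• abstracts chlorine, the α-chloroalkyl radical adds 3-exo to the enone β-carbon (new C3–C4 bond), the cyclopropylcarbinyl radical opens to the ring-expanded tertiary C5 radical, and this expels Cl• (which carries the chain by taking H from Bu3SnH) to give the conjugated dienone with C6 untouched; the closest known reaction type is the tin-hydride ring expansion of 4-(dichloromethyl)cyclohexa-2,5-dienones to tropones.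

Step 4
Reactants: 8 (6S)-5-methyl-6-{[tri(propan-2-yl)silyl]ethynyl}cyclohepta-2,4-dien-1-one; 9 5-bromo-2-methylpent-2-ene
Product: 13 (5S,6S)-5-methyl-5-(4-methylpent-3-en-1-yl)-6-{[tri(propan-2-yl)silyl]ethynyl}cyclohept-2-en-1-one, via Grignard reagent 10 (not isolated), via silyl dienol ether 11 (not isolated), via deconjugated enone 12 (not isolated)
Conditions: 9, Mg, THF; then 8, CuBr·SMe2 (20 mol%), TMSCl, DMPU, THF, −78 to −30 °C; then K2CO3, MeOH, rt
Reagents that add atoms: none
Why: Copper-catalysed, TMSCl-accelerated 1,6-conjugate addition of the Grignard reagent to the δ-carbon C5, on the face opposite the vicinal pseudo-axial C6 alkynyl group, sets the quaternary centre (side chain trans, methyl cis to the alkyne); methanolysis of the silyl dienol ether and base equilibration move the double bond into conjugation (any remaining 12 converges under the basic conditions of step 5).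

Step 5
Reactants: 13 (5S,6S)-5-methyl-5-(4-methylpent-3-en-1-yl)-6-{[tri(propan-2-yl)silyl]ethynyl}cyclohept-2-en-1-one; 14 formaldehyde
Product: 15 (5S,6S)-2-(hydroxymethyl)-5-methyl-5-(4-methylpent-3-en-1-yl)-6-{[tri(propan-2-yl)silyl]ethynyl}cyclohept-2-en-1-one
Conditions: 37% aq. HCHO, DMAP (0.3 equiv), THF–H2O, rt
Reagents that add atoms: none
Why: Morita–Baylis–Hillman reaction: DMAP adds to C3, the enolate is hydroxymethylated at C2 and DMAP is expelled; no stereocentre is formed or touched.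

Step 6
Reactants: 15 (5S,6S)-2-(hydroxymethyl)-5-methyl-5-(4-methylpent-3-en-1-yl)-6-{[tri(propan-2-yl)silyl]ethynyl}cyclohept-2-en-1-one; 16 N,N-dimethylmethaniminium iodide (Eschenmoser's salt)
Product: 20 (5S,6R)-2-(hydroxymethyl)-5-methyl-7-methylidene-5-(4-methylpent-3-en-1-yl)-6-{[tri(propan-2-yl)silyl]ethynyl}cyclohept-2-en-1-one, via dilithium enolate 17 (not isolated), via Mannich base 18 (not isolated), via ammonium iodide 19 (not isolated)
Conditions: LiN(i-Pr)2 (2.2 equiv), THF, −78 °C, then 16, −78 to 0 °C; MeI, MeOH, rt; aq. NaHCO3, CH2Cl2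
Reagents that add atoms: none
Why: Kinetic α′-deprotonation (alkoxide plus C7 enolate), Mannich reaction with Eschenmoser's salt, N-methylation and E1cB elimination give the α′-methylene ketone; C6 is unchanged in space (its descriptor changes only because C7 becomes sp2).

Step 7
Reactants: 20 (5S,6R)-2-(hydroxymethyl)-5-methyl-7-methylidene-5-(4-methylpent-3-en-1-yl)-6-{[tri(propan-2-yl)silyl]ethynyl}cyclohept-2-en-1-one; 21 2-oxopropanoic acid (pyruvic acid)
Product: 22 (5S,6S,7R)-2-(hydroxymethyl)-5-methyl-5-(4-methylpent-3-en-1-yl)-7-(2-oxopropyl)-6-{[tri(propan-2-yl)silyl]ethynyl}cyclohept-2-en-1-one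
Conditions: [Ir(dF(CF3)ppy)2(dtbbpy)]PF6 (1 mol%), K2HPO4, DME–H2O, blue LEDs, rt
Reagents that add atoms: none
Why: Photoredox decarboxylative acyl-radical conjugate addition (Giese type): the acetyl radical from pyruvate adds to the exocyclic CH2, the α-keto radical is reduced to the enolate, and this is protonated at C7 on the face opposite the vicinal silylalkynyl group and the syn C5 methyl, giving the 6,7-cis (7R) ketone.

Step 8
Reactants: 22 (5S,6S,7R)-2-(hydroxymethyl)-5-methyl-5-(4-methylpent-3-en-1-yl)-7-(2-oxopropyl)-6-{[tri(propan-2-yl)silyl]ethynyl}cyclohept-2-en-1-one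
Product: 23 (5S,6S,7R)-6-ethynyl-2-(hydroxymethyl)-5-methyl-5-(4-methylpent-3-en-1-yl)-7-(2-oxopropyl)cyclohept-2-en-1-one
Conditions: Bu4NF, AcOH (1:1), THF, 0 °C to rt
Reagents that add atoms: none
Why: Fluoride-induced protodesilylation of the alkynylsilane; the acetic acid buffer keeps the medium non-basic so the epimerisable C7 centre is preserved.

Step 9
Reactants: 23 (5S,6S,7R)-6-ethynyl-2-(hydroxymethyl)-5-methyl-5-(4-methylpent-3-en-1-yl)-7-(2-oxopropyl)cyclohept-2-en-1-one; 24 3-methylbut-2-enoic acid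
Product: 25 (1Z)-2-[(5S,6S,7R)-2-(hydroxymethyl)-5-methyl-5-(4-methylpent-3-en-1-yl)-1-oxo-7-(2-oxopropyl)cyclohept-2-en-6-yl]ethenyl 3-methylbut-2-enoate
Conditions: Ru(methallyl)2(dppb) (5 mol%), toluene, 50 °C
Reagents that add atoms: none
Why: Ruthenium-catalysed anti-Markovnikov addition of a carboxylic acid to a terminal alkyne through a ruthenium vinylidene; carboxylate attack at the terminal carbon and protonolysis give the (Z)-enol ester, and no sp3 stereocentre is touched.

Step 10
Reactants: 25 (1Z)-2-[(5S,6S,7R)-2-(hydroxymethyl)-5-methyl-5-(4-methylpent-3-en-1-yl)-1-oxo-7-(2-oxopropyl)cyclohept-2-en-6-yl]ethenyl 3-methylbut-2-enoate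
Product: 26 (1Z)-2-[(5S,6S,7R)-5-[(2E)-4-hydroperoxy-4-methylpent-2-en-1-yl]-2-(hydroxymethyl)-5-methyl-1-oxo-7-(2-oxopropyl)cyclohept-2-en-6-yl]ethenyl 3-methylbut-2-enoate (CNP0283385.3)
Conditions: O2, tetraphenylporphyrin (cat.), visible light, CH2Cl2, −20 °C; chromatography
Reagents that add atoms: dioxygen, O=O
Why: Schenck ene reaction of singlet oxygen with the trisubstituted alkene: oxygen bonds to the dimethyl-substituted carbon with abstraction of the allylic CH2 hydrogen, giving the tertiary hydroperoxide and the shifted (E)-alkene without a new stereocentre; the regioisomeric secondary hydroperoxide (about half of the material) is removed by chromatography, and the enone, enol ester and senecioate alkenes are too electron-poor to compete.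

**Compound list**

1 | 4-methylphenol (p-cresol) | Cc1ccc(O)cc1 | starting material
2 | trichloromethane (chloroform) | ClC(Cl)Cl | starting material
3 | 4-(dichloromethyl)-4-methylcyclohexa-2,5-dien-1-one | O=C1C=CC(C)(C(Cl)Cl)C=C1 | intermediate
4 | ethynyltri(propan-2-yl)silane | C#C[Si](C(C)C)(C(C)C)C(C)C | starting material
5 | dimethyl{[tri(propan-2-yl)silyl]ethynyl}alumane | C[Al](C)C#C[Si](C(C)C)(C(C)C)C(C)C | intermediate
6 | dimethyl{[(3R,4S)-4-(dichloromethyl)-4-methyl-3-{[tri(propan-2-yl)silyl]ethynyl}cyclohexa-1,5-dien-1-yl]oxy}alumane (aluminium dienolate of 7) | C1=C(O[Al](C)C)C=C[C@](C)(C(Cl)Cl)[C@H]1C#C[Si](C(C)C)(C(C)C)C(C)C | intermediate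
7 | (4S,5R)-4-(dichloromethyl)-4-methyl-5-{[tri(propan-2-yl)silyl]ethynyl}cyclohex-2-en-1-one | C1C(=O)C=C[C@](C)(C(Cl)Cl)[C@H]1C#C[Si](C(C)C)(C(C)C)C(C)C | intermediate
8 | (6S)-5-methyl-6-{[tri(propan-2-yl)silyl]ethynyl}cyclohepta-2,4-dien-1-one | C1C(=O)C=CC=C(C)[C@H]1C#C[Si](C(C)C)(C(C)C)C(C)C | intermediate
9 | 5-bromo-2-methylpent-2-ene | CC(C)=CCCBr | starting material
10 | bromo(4-methylpent-3-en-1-yl)magnesium | CC(C)=CCC[Mg]Br | intermediate
11 | trimethyl{[(5S,6S)-5-methyl-5-(4-methylpent-3-en-1-yl)-6-{[tri(propan-2-yl)silyl]ethynyl}cyclohepta-1,3-dien-1-yl]oxy}silane | C1C(O[Si](C)(C)C)=CC=C[C@](C)(CCC=C(C)C)[C@H]1C#C[Si](C(C)C)(C(C)C)C(C)C | intermediate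
12 | (5S,6S)-5-methyl-5-(4-methylpent-3-en-1-yl)-6-{[tri(propan-2-yl)silyl]ethynyl}cyclohept-3-en-1-one | C1C(=O)CC=C[C@](C)(CCC=C(C)C)[C@H]1C#C[Si](C(C)C)(C(C)C)C(C)C | intermediate
13 | (5S,6S)-5-methyl-5-(4-methylpent-3-en-1-yl)-6-{[tri(propan-2-yl)silyl]ethynyl}cyclohept-2-en-1-one | C1C(=O)C=CC[C@](C)(CCC=C(C)C)[C@H]1C#C[Si](C(C)C)(C(C)C)C(C)C | intermediate
14 | formaldehyde | C=O | starting material
15 | (5S,6S)-2-(hydroxymethyl)-5-methyl-5-(4-methylpent-3-en-1-yl)-6-{[tri(propan-2-yl)silyl]ethynyl}cyclohept-2-en-1-one | C1C(=O)C(CO)=CC[C@](C)(CCC=C(C)C)[C@H]1C#C[Si](C(C)C)(C(C)C)C(C)C | intermediate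
16 | N,N-dimethylmethaniminium iodide (Eschenmoser's salt) | C=[N+](C)C.[I-] | starting material
17 | dilithium salt of 15 (lithium alkoxide of the CH2OH group plus lithium C1=C7 enolate) | C1=C(O[Li])C(CO[Li])=CC[C@](C)(CCC=C(C)C)[C@H]1C#C[Si](C(C)C)(C(C)C)C(C)C | intermediate
18 | (5S,6S)-7-[(dimethylamino)methyl]-2-(hydroxymethyl)-5-methyl-5-(4-methylpent-3-en-1-yl)-6-{[tri(propan-2-yl)silyl]ethynyl}cyclohept-2-en-1-one (C7 epimers) | CN(C)CC1C(=O)C(CO)=CC[C@](C)(CCC=C(C)C)[C@H]1C#C[Si](C(C)C)(C(C)C)C(C)C | intermediate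
19 | N-methyl quaternary ammonium iodide of 18 (C7 epimers) | C[N+](C)(C)CC1C(=O)C(CO)=CC[C@](C)(CCC=C(C)C)[C@H]1C#C[Si](C(C)C)(C(C)C)C(C)C.[I-] | intermediate
20 | (5S,6R)-2-(hydroxymethyl)-5-methyl-7-methylidene-5-(4-methylpent-3-en-1-yl)-6-{[tri(propan-2-yl)silyl]ethynyl}cyclohept-2-en-1-one | C=C1C(=O)C(CO)=CC[C@](C)(CCC=C(C)C)[C@H]1C#C[Si](C(C)C)(C(C)C)C(C)C | intermediate
21 | 2-oxopropanoic acid (pyruvic acid) | CC(=O)C(=O)O | starting material
22 | (5S,6S,7R)-2-(hydroxymethyl)-5-methyl-5-(4-methylpent-3-en-1-yl)-7-(2-oxopropyl)-6-{[tri(propan-2-yl)silyl]ethynyl}cyclohept-2-en-1-one | CC(=O)C[C@H]1C(=O)C(CO)=CC[C@](C)(CCC=C(C)C)[C@H]1C#C[Si](C(C)C)(C(C)C)C(C)C | intermediate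
23 | (5S,6S,7R)-6-ethynyl-2-(hydroxymethyl)-5-methyl-5-(4-methylpent-3-en-1-yl)-7-(2-oxopropyl)cyclohept-2-en-1-one | CC(=O)C[C@H]1C(=O)C(CO)=CC[C@](C)(CCC=C(C)C)[C@H]1C#C | intermediate
24 | 3-methylbut-2-enoic acid | CC(C)=CC(=O)O | starting material
25 | (1Z)-2-[(5S,6S,7R)-2-(hydroxymethyl)-5-methyl-5-(4-methylpent-3-en-1-yl)-1-oxo-7-(2-oxopropyl)cyclohept-2-en-6-yl]ethenyl 3-methylbut-2-enoate | CC(=O)C[C@H]1C(=O)C(CO)=CC[C@](C)(CCC=C(C)C)[C@H]1/C=C\OC(=O)C=C(C)C | intermediate
26 | (1Z)-2-[(5S,6S,7R)-5-[(2E)-4-hydroperoxy-4-methylpent-2-en-1-yl]-2-(hydroxymethyl)-5-methyl-1-oxo-7-(2-oxopropyl)cyclohept-2-en-6-yl]ethenyl 3-methylbut-2-enoate | CC(=O)C[C@H]1C(=O)C(CO)=CC[C@](C)(C/C=C/C(C)(C)OO)[C@H]1/C=C\OC(=O)C=C(C)C | target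

**Step count and risks**

Total steps: 10. Longest linear sequence: 10 (fully linear from p-cresol).

The three steps most likely to fail are steps 2, 4 and 7.

Step 2 may give low enantioselectivity, because the desymmetrising alkynylation of a cyclohexadienone is untested. The fallback gives up asymmetric induction: starting from 3, the same alkynylalane 5 is added with an achiral catalyst (Ni(acac)2 reduced with i-Bu2AlH, no ligand) to give the racemate, which contains 7 and its mirror image (4R,5S)-4-(dichloromethyl)-4-methyl-5-{[tri(propan-2-yl)silyl]ethynyl}cyclohex-2-en-1-one F1. The enantiomers are separated by preparative chromatography on a chiral stationary phase, and the route is rejoined at 7.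

Step 4 may fail because the 1,6-addition has to build a quaternary carbon next to a substituted centre and competes with 1,4-addition. The fallback builds the chain in two stages from a smaller nucleophile. Starting from 8, vinylmagnesium bromide with CuBr·SMe2 and TMSCl transfers the small vinyl group to C5, giving trimethyl{[(5S,6S)-5-ethenyl-5-methyl-6-{[tri(propan-2-yl)silyl]ethynyl}cyclohepta-1,3-dien-1-yl]oxy}silane F2, with the ketone kept masked as the silyl dienol ether. Hydroboration of the vinyl group with 9-BBN-H gives the alkylborane 9-{2-[(5S,6S)-5-methyl-6-{[tri(propan-2-yl)silyl]ethynyl}-1-(trimethylsilyloxy)cyclohepta-1,3-dien-5-yl]ethyl}-9-borabicyclo[3.3.1]nonane F3. B-alkyl Suzuki coupling with 1-bromo-2-methylprop-1-ene (Pd(dppf)Cl2, K3PO4, THF–DMF) then gives the silyl dienol ether 11, where the route is rejoined.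

Step 7 may give poor cis selectivity at C7, because the face control rests on the slim alkynyl group. The fallback replaces the radical acylation by enolate alkylation followed by kinetic reprotonation. Starting from 15, double deprotonation with LiN(i-Pr)2 and alkylation with 3-bromo-2-methoxyprop-1-ene (freshly made from 2-methoxypropene and N-bromosuccinimide) gives mainly the 6,7-trans ketone (5S,6S,7S)-2-(hydroxymethyl)-7-(2-methoxyprop-2-en-1-yl)-5-methyl-5-(4-methylpent-3-en-1-yl)-6-{[tri(propan-2-yl)silyl]ethynyl}cyclohept-2-en-1-one F4. Renewed deprotonation at C7 and quenching at −78 °C with 2,6-di-tert-butylphenol delivers the proton to the face the electrophile used, giving the cis epimer (5S,6S,7R)-2-(hydroxymethyl)-7-(2-methoxyprop-2-en-1-yl)-5-methyl-5-(4-methylpent-3-en-1-yl)-6-{[tri(propan-2-yl)silyl]ethynyl}cyclohept-2-en-1-one F5. Aqueous oxalic acid hydrolyses the enol ether, and the route is rejoined at 22.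

**Further compounds**

F1 | step 2 | (4R,5S)-4-(dichloromethyl)-4-methyl-5-{[tri(propan-2-yl)silyl]ethynyl}cyclohex-2-en-1-one | C1C(=O)C=C[C@@](C)(C(Cl)Cl)[C@@H]1C#C[Si](C(C)C)(C(C)C)C(C)C
F2 | step 4 | trimethyl{[(5S,6S)-5-ethenyl-5-methyl-6-{[tri(propan-2-yl)silyl]ethynyl}cyclohepta-1,3-dien-1-yl]oxy}silane | C1C(O[Si](C)(C)C)=CC=C[C@](C)(C=C)[C@H]1C#C[Si](C(C)C)(C(C)C)C(C)C
F3 | step 4 | 9-{2-[(5S,6S)-5-methyl-6-{[tri(propan-2-yl)silyl]ethynyl}-1-(trimethylsilyloxy)cyclohepta-1,3-dien-5-yl]ethyl}-9-borabicyclo[3.3.1]nonane | C1C(O[Si](C)(C)C)=CC=C[C@](C)(CCB2C3CCCC2CCC3)[C@H]1C#C[Si](C(C)C)(C(C)C)C(C)C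
F4 | step 7 | (5S,6S,7S)-2-(hydroxymethyl)-7-(2-methoxyprop-2-en-1-yl)-5-methyl-5-(4-methylpent-3-en-1-yl)-6-{[tri(propan-2-yl)silyl]ethynyl}cyclohept-2-en-1-one | COC(=C)C[C@@H]1C(=O)C(CO)=CC[C@](C)(CCC=C(C)C)[C@H]1C#C[Si](C(C)C)(C(C)C)C(C)C
F5 | step 7 | (5S,6S,7R)-2-(hydroxymethyl)-7-(2-methoxyprop-2-en-1-yl)-5-methyl-5-(4-methylpent-3-en-1-yl)-6-{[tri(propan-2-yl)silyl]ethynyl}cyclohept-2-en-1-one | COC(=C)C[C@H]1C(=O)C(CO)=CC[C@](C)(CCC=C(C)C)[C@H]1C#C[Si](C(C)C)(C(C)C)C(C)C
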